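**Plan**

1. Rings: A = benzoate ring, B = ring that carries the lactone oxygen, C = pyran on A, D = pyran on B, E = seven-membered lactone ring. Retrosynthetic cuts, in order: the lactone C(=O)–O bond of E; the O–C(CH3)2 bond of C together with its ring alkene (back to a prenyl group on A and a para-quinone on B); the ether C–O bond at the quinone carbon; O–C(CH3)2 and C4a–C4 of D (back to 2,5-dihydroxy-1,4-benzoquinone and 3-methylbut-2-enal); the two aryl–CH2 bonds of A (back to a phloroglucinol carboxylate and prenyl bromide).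
2. Forward order of ring formation: D (on the quinone), then the diaryl ether, then C (key step), then E.
3. Feature that makes the key event possible: on ring B the free hydroxyl and the lactone oxygen are para (C-8 and C-5 of chromene D), so B can be carried as the 5,8-quinone. Its C-6 ether oxygen is bonded to the ring-A carbon that lies ortho to one prenyl-bearing carbon, so the quinone C-5 carbonyl sits next to one prenyl CH2 only. It can therefore oxidise just that prenyl-phenol pair to the o-quinone methide that closes ring C, and ends as the hydroquinone that ring E needs.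
4. Ring A stays mirror-symmetric (two prenyl groups, two equivalent ortho hydroxyls) until the ether is made, so no regiochemical choice arises before the key step. Helpers: silyl ether on the 4-oxygen of A (removed in step 7), allyl ester (removed in step 9), quinone level of B (used up in step 8).
5. Stereochemistry: the target has no stereocentre; the two pyran alkenes are cis by ring constraint and come from the electrocyclisations.

Key step: step 8

Assumption: 2,4,6-trihydroxybenzoic acid is used as its commercial monohydrate, and the exocyclic alkene geometry of intermediates 8 and 13 is left undefined because the isomers should interconvert and only the dienone with the chain syn to the carbonyl closes.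

**Route**

Step 1
Reactants: 1 2,4,6-trihydroxybenzoic acid
Product: 2 prop-2-en-1-yl 2,4,6-trihydroxybenzoate
Conditions: allyl bromide (1.05 equiv), KHCO3 (1.1 equiv), DMF, rt
Reagents that add atoms: allyl bromide, C=CCBr
Why: Carboxylate O-alkylation (SN2), in which KHCO3 ionises only the carboxylic acid, so the phenols stay free and the acid is never heated, which avoids decarboxylation.

Step 2
Reactants: 2 prop-2-en-1-yl 2,4,6-trihydroxybenzoate; 3 1-bromo-3-methylbut-2-ene (2.2 equiv)
Product: 4 prop-2-en-1-yl 2,4,6-trihydroxy-3,5-bis(3-methylbut-2-en-1-yl)benzoate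
Conditions: 3 (2.2 equiv), 10% aq KOH, 0 °C
Reagents that add atoms: none
Why: Twofold C-alkylation of a phloroglucinol polyanion in water (the known C-prenylation of acylphloroglucinols), where solvation of the phenoxide oxygens favours attack through carbon; both nuclear C–H positions are used, so no regiochemical question remains and the ionised, hindered ester should resist hydrolysis.

Step 3
Reactants: 4 prop-2-en-1-yl 2,4,6-trihydroxy-3,5-bis(3-methylbut-2-en-1-yl)benzoate
Product: 5 prop-2-en-1-yl 4-[(tert-butyldimethylsilyl)oxy]-2,6-dihydroxy-3,5-bis(3-methylbut-2-en-1-yl)benzoate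
Conditions: TBSCl (1.1 equiv), imidazole, DMF, 0 °C to rt
Reagents that add atoms: tert-butyldimethylsilyl chloride, CC(C)(C)[Si](C)(C)Cl
Why: Phenol silylation, in which the 2- and 6-hydroxyls are held in hydrogen bonds to the ester so that the 4-hydroxyl should react, which blocks the oxygen that would otherwise attack the quinone first in step 6.

Step 4
Reactants: 6 2,5-dihydroxy-1,4-benzoquinone; 7 3-methylbut-2-enal
Product: 9 6-hydroxy-2,2-dimethyl-2H-chromene-5,8-dione, via alkylidene trione 8 (not isolated)
Conditions: ethylenediammonium diacetate (10 mol%), EtOH, 70 °C; 6 in twofold excess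
Reagents that add atoms: none
Why: Knoevenagel condensation at C-3 of the vinylogous acid followed by oxa-6π electrocyclisation of 1-oxatriene 8 (the known annulation of 2-hydroxy-1,4-quinones with enals); closure on either flanking carbonyl oxygen gives the same hydroxy-para-quinone after tautomerisation, and the excess of 6 should limit a second annulation.

Step 5
Reactants: 9 6-hydroxy-2,2-dimethyl-2H-chromene-5,8-dione
Product: 10 6-chloro-2,2-dimethyl-2H-chromene-5,8-dione
Conditions: (COCl)2 (1.2 equiv), DMF (cat.), CH2Cl2, 0 °C to rt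
Reagents that add atoms: oxalyl chloride, O=C(Cl)C(=O)Cl
Why: Conversion of a vinylogous carboxylic acid into its vinylogous acid chloride through a Vilsmeier-type chloroiminium salt, as known for 2-hydroxy-1,4-naphthoquinone.

Step 6
Reactants: 5 prop-2-en-1-yl 4-[(tert-butyldimethylsilyl)oxy]-2,6-dihydroxy-3,5-bis(3-methylbut-2-en-1-yl)benzoate; 10 6-chloro-2,2-dimethyl-2H-chromene-5,8-dione
Product: 11 prop-2-en-1-yl 4-[(tert-butyldimethylsilyl)oxy]-2-[(2,2-dimethyl-5,8-dioxo-5,8-dihydro-2H-chromen-6-yl)oxy]-6-hydroxy-3,5-bis(3-methylbut-2-en-1-yl)benzoate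
Conditions: NaH (1.0 equiv), THF, 0 °C; then 10 (1.05 equiv), 0 °C to rt
Reagents that add atoms: none
Why: Addition–elimination of a phenoxide on a halo-quinone (the known route to aryloxyquinones), in which the C-8 carbonyl is the more electrophilic one because C-5 is a vinylogous ester of the pyran oxygen, so attack should go to C-6 with loss of chloride; the two free hydroxyls of 5 are equivalent by symmetry.

Step 7
Reactants: 11 prop-2-en-1-yl 4-[(tert-butyldimethylsilyl)oxy]-2-[(2,2-dimethyl-5,8-dioxo-5,8-dihydro-2H-chromen-6-yl)oxy]-6-hydroxy-3,5-bis(3-methylbut-2-en-1-yl)benzoate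
Product: 12 prop-2-en-1-yl 2-[(2,2-dimethyl-5,8-dioxo-5,8-dihydro-2H-chromen-6-yl)oxy]-4,6-dihydroxy-3,5-bis(3-methylbut-2-en-1-yl)benzoate
Conditions: TBAF (1.1 equiv), AcOH (1.5 equiv), THF, 0 °C
Reagents that add atoms: none
Why: Fluoride cleavage of an aryl silyl ether, buffered with acetic acid so that no free phenoxide is present that could exchange the aryloxy group on the quinone.

Step 8
Reactants: 12 prop-2-en-1-yl 2-[(2,2-dimethyl-5,8-dioxo-5,8-dihydro-2H-chromen-6-yl)oxy]-4,6-dihydroxy-3,5-bis(3-methylbut-2-en-1-yl)benzoate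
Product: 14 prop-2-en-1-yl 5-[(5,8-dihydroxy-2,2-dimethyl-2H-chromen-6-yl)oxy]-7-hydroxy-2,2-dimethyl-8-(3-methylbut-2-en-1-yl)-2H-chromene-6-carboxylate, via o-quinone methide 13 (not isolated)
Conditions: PhCl (0.005 M, degassed), 110 °C, dark, argon
Reagents that add atoms: none
Why: Proposed new method: the 5,8-quinone of ring B is tied through the ether oxygen to the ring-A carbon next to one prenyl group, so its C-5 carbonyl oxygen should take a hydrogen from that benzylic, allylic CH2 through an eight-membered cyclic transition state while a phenolic hydrogen of ring A follows, which gives the hydroquinone-bearing o-quinone methide 13 in a redox-neutral isomerisation that should be exergonic, since reduction of an alkoxy-aryloxy-quinone releases more free energy than the dehydrogenative ring closure consumes. The closest known reaction types are the DDQ dehydrogenation of o-prenylphenols to 2,2-dimethyl-2H-chromenes and the thermal or base-induced isomerisation of prenylquinones to chromenols, both of which pass through a quinone-generated o-quinone methide. Ring C then closes by thermal disrotatory oxa-6π electrocyclisation of the dienone O=C–C=CH–CH=C(CH3)2 of 13, which forms the O–C(CH3)2 bond and restores the aromaticity of ring A. No stereocentre is formed, and the new ring alkene is cis by ring constraint. The step needs site selectivity between the two prenyl groups and between the hydroxyls: only the proximal prenyl can reach the quinone within the molecule, its carbon has the 4-hydroxyl as the sole ortho hydroxyl (the other neighbour is the ether oxygen), and the distal prenyl could be oxidised only bimolecularly, which the 0.005 M concentration should suppress. Neutral, base-free conditions keep the phenols protonated so that aryloxy exchange on the quinone should not compete, and any reversible oxa-Michael adduct of 13 should drain into the chromene.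

Step 9
Reactants: 14 prop-2-en-1-yl 5-[(5,8-dihydroxy-2,2-dimethyl-2H-chromen-6-yl)oxy]-7-hydroxy-2,2-dimethyl-8-(3-methylbut-2-en-1-yl)-2H-chromene-6-carboxylate
Product: 15 5-[(5,8-dihydroxy-2,2-dimethyl-2H-chromen-6-yl)oxy]-7-hydroxy-2,2-dimethyl-8-(3-methylbut-2-en-1-yl)-2H-chromene-6-carboxylic acid
Conditions: Pd(PPh3)4 (5 mol%), morpholine (5 equiv), THF, rt, argon
Reagents that add atoms: none
Why: Tsuji–Trost deallylation, in which zerovalent palladium ionises the allyl ester to a π-allyl complex of divalent palladium that morpholine captures, while the prenyl group and the chromene alkenes carry no leaving group and should stay untouched.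

Step 10
Reactants: 15 5-[(5,8-dihydroxy-2,2-dimethyl-2H-chromen-6-yl)oxy]-7-hydroxy-2,2-dimethyl-8-(3-methylbut-2-en-1-yl)-2H-chromene-6-carboxylic acid
Product: 16 Garcinisidone D
Conditions: DCC (1.2 equiv), DMAP (10 mol%), CH2Cl2 (0.005 M), 0 °C to rt, argon
Reagents that add atoms: none
Why: Carbodiimide lactonisation of a 2-(2-hydroxyaryloxy)benzoic acid (the classical depsidone ring closure), in which only the hydroxyl ortho to the ether oxygen can reach the activated carboxyl, so the seven-membered ring should form under high dilution.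

**Compound list**

1 | 2,4,6-trihydroxybenzoic acid | O=C(O)c1c(O)cc(O)cc1O | starting material
2 | prop-2-en-1-yl 2,4,6-trihydroxybenzoate | C=CCOC(=O)c1c(O)cc(O)cc1O | intermediate
3 | 1-bromo-3-methylbut-2-ene (prenyl bromide) | CC(C)=CCBr | starting material
4 | prop-2-en-1-yl 2,4,6-trihydroxy-3,5-bis(3-methylbut-2-en-1-yl)benzoate | C=CCOC(=O)c1c(O)c(CC=C(C)C)c(O)c(CC=C(C)C)c1O | intermediate
5 | prop-2-en-1-yl 4-[(tert-butyldimethylsilyl)oxy]-2,6-dihydroxy-3,5-bis(3-methylbut-2-en-1-yl)benzoate | C=CCOC(=O)c1c(O)c(CC=C(C)C)c(O[Si](C)(C)C(C)(C)C)c(CC=C(C)C)c1O | intermediate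
6 | 2,5-dihydroxy-1,4-benzoquinone | O=C1C=C(O)C(=O)C=C1O | starting material
7 | 3-methylbut-2-enal | CC(C)=CC=O | starting material
8 | 5-hydroxy-3-(3-methylbut-2-en-1-ylidene)cyclohex-5-ene-1,2,4-trione | CC(C)=CC=C1C(=O)C(=O)C=C(O)C1=O | intermediate (not isolated)
9 | 6-hydroxy-2,2-dimethyl-2H-chromene-5,8-dione | CC1(C)C=CC2=C(O1)C(=O)C=C(O)C2=O | intermediate
10 | 6-chloro-2,2-dimethyl-2H-chromene-5,8-dione | CC1(C)C=CC2=C(O1)C(=O)C=C(Cl)C2=O | intermediate
11 | prop-2-en-1-yl 4-[(tert-butyldimethylsilyl)oxy]-2-[(2,2-dimethyl-5,8-dioxo-5,8-dihydro-2H-chromen-6-yl)oxy]-6-hydroxy-3,5-bis(3-methylbut-2-en-1-yl)benzoate | C=CCOC(=O)c1c(O)c(CC=C(C)C)c(O[Si](C)(C)C(C)(C)C)c(CC=C(C)C)c1OC1=CC(=O)C2=C(C=CC(C)(C)O2)C1=O | intermediate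
12 | prop-2-en-1-yl 2-[(2,2-dimethyl-5,8-dioxo-5,8-dihydro-2H-chromen-6-yl)oxy]-4,6-dihydroxy-3,5-bis(3-methylbut-2-en-1-yl)benzoate | C=CCOC(=O)c1c(O)c(CC=C(C)C)c(O)c(CC=C(C)C)c1OC1=CC(=O)C2=C(C=CC(C)(C)O2)C1=O | intermediate
13 | prop-2-en-1-yl 2-[(5,8-dihydroxy-2,2-dimethyl-2H-chromen-6-yl)oxy]-6-hydroxy-5-(3-methylbut-2-en-1-yl)-3-(3-methylbut-2-en-1-ylidene)-4-oxocyclohexa-1,5-diene-1-carboxylate | C=CCOC(=O)C1=C(Oc2cc(O)c3OC(C)(C)C=Cc3c2O)C(=CC=C(C)C)C(=O)C(CC=C(C)C)=C1O | intermediate (not isolated)
14 | prop-2-en-1-yl 5-[(5,8-dihydroxy-2,2-dimethyl-2H-chromen-6-yl)oxy]-7-hydroxy-2,2-dimethyl-8-(3-methylbut-2-en-1-yl)-2H-chromene-6-carboxylate | C=CCOC(=O)c1c(O)c(CC=C(C)C)c2OC(C)(C)C=Cc2c1Oc1cc(O)c2OC(C)(C)C=Cc2c1O | intermediate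
15 | 5-[(5,8-dihydroxy-2,2-dimethyl-2H-chromen-6-yl)oxy]-7-hydroxy-2,2-dimethyl-8-(3-methylbut-2-en-1-yl)-2H-chromene-6-carboxylic acid | O=C(O)c1c(O)c(CC=C(C)C)c2OC(C)(C)C=Cc2c1Oc1cc(O)c2OC(C)(C)C=Cc2c1O | intermediate
16 | Garcinisidone D | CC(C)=CCc1c(O)c2c(c3c1OC(C)(C)C=C3)Oc1cc(O)c3c(c1OC2=O)C=CC(C)(C)O3 | target

**Step count**

Total steps: 10. Longest linear sequence: 8 steps (steps 1, 2, 3, 6, 7, 8, 9, 10).

**Steps most likely to fail**

1. Step 8. The hydrogen transfer to the weakly oxidising alkoxy-aryloxy-quinone may be too slow, so that bimolecular redox chemistry, aryloxy exchange or recombination of radical intermediates takes over. The fallback uses the known aryl propargyl ether Claisen cascade in a mono-prenyl series; it sets out from 2 (and uses 10) and comes back at 14. Compound 2 would be C-prenylated once (3, 1.0 equiv, 10% aq KOH, 0 °C) to prop-2-en-1-yl 2,4,6-trihydroxy-3-(3-methylbut-2-en-1-yl)benzoate F1. Its 4-hydroxyl would be etherified with 3-chloro-3-methylbut-1-yne (K2CO3, KI, CuI cat., acetone, 55 °C) to prop-2-en-1-yl 2,6-dihydroxy-4-[(2-methylbut-3-yn-2-yl)oxy]-3-(3-methylbut-2-en-1-yl)benzoate F2. The sodium salt of F2 (NaH, THF, 0 °C) would be joined to 10 as in step 6 to give prop-2-en-1-yl 6-[(2,2-dimethyl-5,8-dioxo-5,8-dihydro-2H-chromen-6-yl)oxy]-2-hydroxy-4-[(2-methylbut-3-yn-2-yl)oxy]-3-(3-methylbut-2-en-1-yl)benzoate F3; the hydroxyl flanked by hydrogen is expected to react in preference to the one flanked by the prenyl group. Na2S2O4 in THF–H2O would reduce the quinone to prop-2-en-1-yl 6-[(5,8-dihydroxy-2,2-dimethyl-2H-chromen-6-yl)oxy]-2-hydroxy-4-[(2-methylbut-3-yn-2-yl)oxy]-3-(3-methylbut-2-en-1-yl)benzoate F4. Heating F4 in xylene at 140 °C under argon should bring about the aromatic propargyl Claisen rearrangement, 1,5-hydrogen shift and oxa-6π closure at the only free ortho position, giving 14.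

2. Step 2. Over-alkylation at carbon (geminal diprenylation with loss of aromaticity) and O-alkylation may consume the material before both nuclear positions are prenylated. The fallback replaces phenoxide C-alkylation by a twofold aromatic Claisen rearrangement; it sets out from 2 and comes back at 5. Compound 2 would be silylated at the 4-hydroxyl (TBSCl, imidazole, DMF) to prop-2-en-1-yl 4-[(tert-butyldimethylsilyl)oxy]-2,6-dihydroxybenzoate F5. Both remaining hydroxyls would be etherified with 3-chloro-3-methylbut-1-yne (CuCl2·2H2O cat., DBU, MeCN, 0 °C) to prop-2-en-1-yl 4-[(tert-butyldimethylsilyl)oxy]-2,6-bis[(2-methylbut-3-yn-2-yl)oxy]benzoate F6. Semihydrogenation (H2, Pd/CaCO3 poisoned with Pb(OAc)2, quinoline, EtOAc) would give prop-2-en-1-yl 4-[(tert-butyldimethylsilyl)oxy]-2,6-bis[(2-methylbut-3-en-2-yl)oxy]benzoate F7. Heating F7 in toluene at 110 °C should move each 1,1-dimethylallyl group to its only free ortho carbon, giving 5.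

3. Step 10. Rearrangement of the O-acylisourea to an N-acylurea, acylation between molecules, or air oxidation of the hydroquinone may outrun the closure of the seven-membered ring at the hindered carboxyl. The fallback separates activation from ring closure through an isolable active ester; it sets out from 15 and comes back at 16. Acid 15 would be treated with pentafluorophenyl trifluoroacetate and pyridine in DMF at 0 °C to give pentafluorophenyl 5-[(5,8-dihydroxy-2,2-dimethyl-2H-chromen-6-yl)oxy]-7-hydroxy-2,2-dimethyl-8-(3-methylbut-2-en-1-yl)-2H-chromene-6-carboxylate F8. Slow addition of F8 to iPr2NEt in dilute MeCN under argon should close the lactone by transacylation with loss of pentafluorophenol, giving 16.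

**Further compounds**

F1 | step 8 | prop-2-en-1-yl 2,4,6-trihydroxy-3-(3-methylbut-2-en-1-yl)benzoate | C=CCOC(=O)c1c(O)cc(O)c(CC=C(C)C)c1O
F2 | step 8 | prop-2-en-1-yl 2,6-dihydroxy-4-[(2-methylbut-3-yn-2-yl)oxy]-3-(3-methylbut-2-en-1-yl)benzoate | C=CCOC(=O)c1c(O)cc(OC(C)(C)C#C)c(CC=C(C)C)c1O
F3 | step 8 | prop-2-en-1-yl 6-[(2,2-dimethyl-5,8-dioxo-5,8-dihydro-2H-chromen-6-yl)oxy]-2-hydroxy-4-[(2-methylbut-3-yn-2-yl)oxy]-3-(3-methylbut-2-en-1-yl)benzoate | C=CCOC(=O)c1c(O)c(CC=C(C)C)c(OC(C)(C)C#C)cc1OC1=CC(=O)C2=C(C=CC(C)(C)O2)C1=O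
F4 | step 8 | prop-2-en-1-yl 6-[(5,8-dihydroxy-2,2-dimethyl-2H-chromen-6-yl)oxy]-2-hydroxy-4-[(2-methylbut-3-yn-2-yl)oxy]-3-(3-methylbut-2-en-1-yl)benzoate | C=CCOC(=O)c1c(O)c(CC=C(C)C)c(OC(C)(C)C#C)cc1Oc1cc(O)c2OC(C)(C)C=Cc2c1O
F5 | step 2 | prop-2-en-1-yl 4-[(tert-butyldimethylsilyl)oxy]-2,6-dihydroxybenzoate | C=CCOC(=O)c1c(O)cc(O[Si](C)(C)C(C)(C)C)cc1O
F6 | step 2 | prop-2-en-1-yl 4-[(tert-butyldimethylsilyl)oxy]-2,6-bis[(2-methylbut-3-yn-2-yl)oxy]benzoate | C=CCOC(=O)c1c(OC(C)(C)C#C)cc(O[Si](C)(C)C(C)(C)C)cc1OC(C)(C)C#C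
F7 | step 2 | prop-2-en-1-yl 4-[(tert-butyldimethylsilyl)oxy]-2,6-bis[(2-methylbut-3-en-2-yl)oxy]benzoate | C=CCOC(=O)c1c(OC(C)(C)C=C)cc(O[Si](C)(C)C(C)(C)C)cc1OC(C)(C)C=C
F8 | step 10 | pentafluorophenyl 5-[(5,8-dihydroxy-2,2-dimethyl-2H-chromen-6-yl)oxy]-7-hydroxy-2,2-dimethyl-8-(3-methylbut-2-en-1-yl)-2H-chromene-6-carboxylate | O=C(Oc1c(F)c(F)c(F)c(F)c1F)c1c(O)c(CC=C(C)C)c2OC(C)(C)C=Cc2c1Oc1cc(O)c2OC(C)(C)C=Cc2c1O
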